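The data come from a simulation for substances that don't exist; the scatter is artificial.

The sum [E] + [Z], with whatever is held in complexes read along with the free species, stayed at its charged value in each of these closed flasks, since the overall change is E -> Z and X comes back. So in the ochre run, charged like the blue run with 50.0 mM of E and 5.00 mM of X, E was the limiting reagent, and my task was to find how much of it remained at 90 min.

| setting | blue | teal | grey | red | ochre |
|---|---|---|---|---|---|
| E | 50.0 mM | 20.0 mM | 50.0 mM | 25.0 mM | 50.0 mM |
| X | 5.00 mM | 5.00 mM | 5.00 mM | 5.00 mM | 5.00 mM |
| Z |  |  | 15.0 mM |  |  |
| time |  |  |  |  | 90 min |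

| run | time / min | [Z] / mM |
|---|---|---|
| blue run | 7.5 | 4.05 |
| blue run | 15 | 8.01 |
| blue run | 22 | 12.08 |
| blue run | 30 | 16.50 |
| blue run | 38 | 20.44 |
| blue run | 45 | 23.78 |
| teal run | 7.5 | 1.86 |
| teal run | 15 | 4.60 |
| teal run | 22 | 5.97 |
| teal run | 30 | 8.21 |
| teal run | 38 | 10.31 |
| teal run | 45 | 11.61 |
| grey run | 7.5 | 19.73 |
| grey run | 15 | 24.93 |
| grey run | 22 | 29.01 |
| grey run | 30 | 34.11 |
| grey run | 38 | 38.44 |
| grey run | 45 | 42.17 |
| red run | 7.5 | 2.73 |
| red run | 15 | 5.12 |
| red run | 22 | 7.53 |
| red run | 30 | 9.93 |
| red run | 38 | 12.15 |
| red run | 45 | 13.83 |

(each reading ± 0.2 mM)

1. apparent order in [E] of the starting rate, round the charge of the blue run (the rate where two percent of its E have turned into Z) (one fixed amount of Z, the same in the runs compared)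
2. the teal run starts with 30.0 mM less of E than the blue run, and with no Z. Compared where both hold the same amount of E, once fifteen percent of what the teal run was charged with has turned into Z, is the teal run faster, slower or alike (within a tenth)?
3. Z in the ochre run at 90 min, as a share of the E charged

- Overall: E -> Z, with X as catalyst.
- Constant volume, constant temperature.
- What is held in complexes is read along with the free species.
- An order is taken over about fifteen percent of the charge, up and down.

I took the blue readings as the ochre run's opening 45 min, and the balance turned each reading of [Z] into a reading of [E]. From these I reckoned the specific rate w, the fraction of the remaining E lost per minute, read as the logarithm of the fall in [E] divided by the time. In the blue run it was 0.0116 /min up to 15 min and 0.0163 /min from 30 min to 45 min, higher later than earlier, whereas its plain rate fell from 0.534 mM/min to 0.485 mM/min.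

These two trends, read off scattered readings, gave my bracket, so long as both went on. Holding the falling plain rate at its late value set a bound from above of 91.2%, and holding the rising w at its late value, starting from 26.2 mM of E, set a bound from below of 74.9%. To tighten it, I noted that the middle of the remaining stretch lay as far beyond the late window as that window lay beyond the early one, so I let w climb by the same step to 0.0210 /min, which gave 79.6%. The forecast gave an order of 0.55 (0.4 to 0.72), a slower teal run, and 80% (73% to 87%) for the ochre run, stepping “with the rate falling from 0.47 to 0.25 mM/min”, which put it inside my bracket.

The ochre run held Z equal to 82.3% of the E charged at 90 min; the order round the blue charge was 0.62, and the teal run was slower, at 0.73 of the blue rate where both held the same amount of E.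

    X + E → Z + X (6.240 /M/min)
    E + Z → 2 Z (0.4062 /M/min)
    2 E ⇌ E2, settled at all times (51.40 /M)

The ochre run thus held 8.84 mM of E at 90 min, each E2 counted as its two E, so, from the blue reading at 45 min, its w averaged 0.0242 /min after that time, higher than my 0.0210 /min. Carried to the grey run, the late blue w gave a time of 42.5 min for the Z made to come to half of the E charged, and the grey run took 40.4 min.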